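## Analysis of the target

The target is a dimeric isoflavan. The upper 3,4-dihydro-2H-chromene (benzo ring A, pyran ring C) carries ring B (2-hydroxy-4,5-dimethoxyphenyl) at C3 and the central benzene ring D at C4; ring D bears, ortho to that bond, C3' of the lower chroman (pyran ring E, benzo ring F). There are three stereocentres, C3 (R), C4 (S) and C3' (R). C3 and C4 are adjacent and trans on ring C, while C3' sits on the ortho carbon of ring D, close enough to C4 to bias reactions there. Four phenols stand beside three methyl ethers, so each phenol needs a group that leaves without touching a methyl ether; benzyl ethers serve, because the skeleton has no benzylic C–O bond. The electron-rich arenes and the doubly benzylic C4–H are sensitive to oxidants and strong acid, and C3 should never become alpha to a carbonyl once it is set. The hard part is C4, a methine carrying two arenes, one of them (ring D) substituted at both ortho positions, next to a second aryl-bearing methine, with relative and absolute configuration to be controlled. Ring D is a second problem: a 1,2,3,5-tetrasubstituted benzene whose two oxygens must end up different. The strategy rests on the C3–C4 unit: read as ring D–CH=CH–[B], its two methines result from adding ring B to C3 and ring A to C4 across an (E)-alkene, and the boron left on C3 is where C2 is attached.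

## Retrosynthetic reasoning

**Protecting groups (38 from 37).** No skeletal bond is cut. The four phenols of 38 are traced to the benzyl ethers of 37. This is decided first because the three methyl ethers must survive to the end, and only hydrogenolysis removes a phenol mask without endangering them. The forward step only has to cleave four O–benzyl bonds.

**Ring C (37 from 36 from 35).** The O1–C2 bond is cut, opening ring C to phenol–alcohol 36. Its ring A hydroxyl is kept distinct from the benzylated ones as the methoxymethyl ether of 35. Cutting the C–O bond rather than a C–C bond lets the crowded C3–C4 unit be built in an open chain, where addition to an alkene has a predictable course. Ring closure then is a substitution at a primary carbon that touches no stereocentre.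

**C2 (35 from 33).** The C3–C2 bond is cut; C2 arises by one-carbon homologation of a C3–boron bond and oxidation. C2 thus enters at the alcohol level, C3 is never alpha to a carbonyl, and the boron left by the key step is used. The forward reaction must insert CH2 into the C–B bond of a hindered secondary benzylic boronic ester with retention.

**Key disconnection (33 from 22, 31 and 30).** The C3–ring B and C4–C4a bonds are cut together. This leaves alkenylboronic ester 22, ring B as aryllithium 31 (made in the flask from bromide 25) and ring A as triflate 30. Three fragments converge, both stereocentres arise in one step, and their relative configuration follows from the alkene geometry. The forward reaction must send ate complex 32 down the 1,2-migration path under palladium catalysis and not into transmetallation. For that reason the boron of 22 carries diol 20 and not the pinacol unit of 18: ate complexes of beta-substituted alkenylboronic pinacol esters tend to hand a carbon group directly to palladium, and the congested oxygens of 20 are meant to close that path.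

**Alkenylboronic ester (22 from 18 from 17).** The boron ligand is exchanged (18 to 22 through acid 21), and the C=C bond is cut back to aldehyde 17. An olefination that brings the boron in with the new carbon gives the (E)-alkene directly. Diol 20 comes from diketone 19 in one step.

**Ring E and oxidation level (17 from 16 from 15).** The aldehyde is traced to benzylic alcohol 16, and the aryl–O bond of ring E is cut to bromo diol 15. A palladium-catalysed C–O coupling needs no phenol protecting group in the lower half, and the two hydroxyls of 15 are told apart by the ring size each would close.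

**C3' (15 from 14 from 12 and 4).** The C3'–C4' bond is cut: enolate 13 of imide 12 is alkylated with bromide 4 under control of auxiliary 10. One hydride reduction of 14 removes the auxiliary and brings the ring D ester to the alcohol level, so the ester costs no separate step. Auxiliary-controlled alkylation was chosen because the aryl group on the new centre is ortho-substituted, which this method tolerates.

**Ring D (12 from 9 from 7 from 6 from 5).** Imide 12 comes from acid 9 and 10. The CH2–CO2H bond of 9 is cut to toluate 7 (lateral lithiation through 8), and 7 is the benzyl methyl diether of 5. Ester 5 already holds the whole pattern of ring D: ester carbon becomes C4, the chelated hydroxyl becomes the methoxy group, the free hydroxyl becomes the phenol, and the methyl group becomes C3'. The hydrogen bond to the ester makes the two hydroxyls chemically different (6, then 7).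

**Small fragments.** Bromide 4 comes from 1 through 2 and 3. Bromide 25 comes from 23 through 24. Triflate 30 comes from 26 through 27 and 29 (formate 28 in between).

## Alternatives that were turned down

**Alternative 1:** carbene insertion into the diarylmethane C–H bonds.
- Disconnection: the C3–C4 bond, with ring C already tied through an ester. Diazo ester A1 (the ring A phenol, carrying the ring A–CH2–ring D methylene, acylated by the ring B aryldiazoacetic acid) would give lactone A2.
- Forward key step: a chiral dirhodium tetracarboxylate decomposes A1, and the donor/acceptor carbene inserts into one of the two C4–H bonds, closing the six-membered lactone.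
- For it: the C4 methylene is doubly benzylic and flanked by electron-rich rings, so its hydrogens are hydridic and well suited to insertion. One step makes the C3–C4 bond, closes ring C and sets both centres. On convergence and on the bonds made while closing ring C it is stronger than the chosen key step, which closes no ring.
- Against it: the two C4 hydrogens are diastereotopic because of C3', so one catalyst must choose a hydrogen and a carbene face against a possible substrate bias. The carbene also has easier targets: cyclopropanation or ring expansion of three electron-rich arenes, and ylide formation at the ortho oxygens of ring B and ring D. Aryl esters prefer the conformation that holds the carbene away from the O-aryl group, and six-membered closure is less favoured than five-membered. A2 has an epimerisable C3 and must still be reduced and reclosed to reach 37, about two extra steps.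
- Comparison: the chosen strategy gives a trans relationship fixed by mechanism, only one catalyst-controlled element, and C2 at the alcohol level.

**Alternative 2:** ring D by Diels–Alder benzannulation.
- Disconnection: two C–C bonds of ring D. Alkynone A3 (ring A aroyl on one alkyne carbon, C3' of the lower chroman on the other) and silyloxy ketene-acetal diene A4 would give benzophenone A5.
- Forward key step: thermal [4+2] cycloaddition, then aromatisation by loss of one acetal alkoxy group and the silyl group.
- For it: it joins the upper and lower halves while creating ring D, and the polarity of ynone and diene dictates the regiochemistry. The methoxy/hydroxyl difference on ring D appears automatically. On convergence for ring D it is stronger than the chosen route, which needs eight linear steps from 5 to aldehyde 17.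
- Against it: the step makes no stereocentre. C4 arrives as a ketone flanked by three ortho substituents, and attaching the C3 unit to it and then controlling two adjacent centres has no reliable solution; the real problem is postponed. In A3 the only existing stereocentre is propargylic and next to an ynone, where propargyl–allenyl isomerisation under heat or base would erase it.
- Comparison: the chosen strategy offers a key step that sets both missing centres and keeps C3' as a plain benzylic methine after step 9.

**Alternative 3:** ammonium enolate plus quinone methide annulation.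
- Disconnection: the C3–C4 and O1–C2 (acyl) bonds. Sulfone A6 releases ortho-quinone methide A7, which combines with ring B arylacetic acid A8 to give trans lactone A9.
- Forward key step: a carbonate base eliminates the sulfinate from A6. The enolate of A8, bound to a chiral isothiourea after activation as a mixed anhydride, adds to the methide carbon (C4), and the phenoxide then closes the lactone.
- For it: one metal-free step closes ring C and sets both centres, with matched polarity (C4 electrophilic, C3 nucleophilic). It is closer to established reactivity than the chosen key step. From aldehyde 17 it would be about two steps shorter. On these points it is as strong or stronger.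
- Against it: A7 carries the twisted, di-ortho-substituted ring D on the methide carbon, and the ring A benzyloxy group is para to that carbon. Both stabilise A7 and lower its electrophilicity, so the Michael step is the weak point. The trans relationship rests on kinetic diastereoselection or on later epimerisation of an alpha-aryl aryl ester, which can also revert to A7 under base. A9 must be reduced and reclosed to reach 37.
- Comparison: the chosen strategy offers a trans relationship enforced by anti addition to a defined alkene, an electrophile at C4 (arylpalladium) that does not depend on quinone methide reactivity, and C2 without a base-labile lactone.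

Key step: step 20

Remark: the antipode of the ligand in step 20 is assigned by analogy and not derived; if the arylpalladium is delivered to the other alkene face, the mirror-image ligand is used and nothing else changes.
Remark: diol 20 is treated as not commercially available and is made in step 13.

## Steps

Step 1
Reactants: 1 2-bromo-4-hydroxybenzaldehyde
Product: 2 4-(benzyloxy)-2-bromobenzaldehyde
Conditions: BnBr, K2CO3, DMF, rt
Reagents that add atoms: benzyl bromide, BrCc1ccccc1
Why: Williamson ether synthesis; the phenoxide is the only nucleophile and the aldehyde cannot enolise.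

Step 2
Reactants: 2 4-(benzyloxy)-2-bromobenzaldehyde
Product: 3 [4-(benzyloxy)-2-bromophenyl]methanol
Conditions: NaBH4, MeOH/THF, 0 °C
Reagents that add atoms: none
Why: Borohydride reduction of an aryl aldehyde; the aryl bromide and the benzyl ether are inert.

Step 3
Reactants: 3 [4-(benzyloxy)-2-bromophenyl]methanol
Product: 4 4-(benzyloxy)-2-bromo-1-(bromomethyl)benzene
Conditions: CBr4, PPh3, CH2Cl2, 0 °C
Reagents that add atoms: tetrabromomethane, BrC(Br)(Br)Br
Why: Appel reaction under neutral conditions, which spare the benzyl ether; the ortho bromine slows ionisation of the 4-alkoxybenzyl bromide, and 4 is used promptly.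

Step 4
Reactants: 5 methyl 2,4-dihydroxy-6-methylbenzoate (methyl orsellinate)
Product: 6 methyl 4-(benzyloxy)-2-hydroxy-6-methylbenzoate
Conditions: BnBr (1.05 equiv), K2CO3, acetone, reflux
Reagents that add atoms: benzyl bromide, BrCc1ccccc1
Why: Regioselective Williamson etherification; the 2-hydroxyl is hydrogen-bonded to the ester carbonyl and hindered, so the free and more acidic 4-hydroxyl reacts.

Step 5
Reactants: 6 methyl 4-(benzyloxy)-2-hydroxy-6-methylbenzoate
Product: 7 methyl 4-(benzyloxy)-2-methoxy-6-methylbenzoate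
Conditions: MeI, K2CO3, DMF, 50 °C
Reagents that add atoms: iodomethane, CI
Why: Williamson methylation of the chelated phenol under more forcing conditions; the two ring D oxygens are now differentiated as in the target.

Step 6
Reactants: 7 methyl 4-(benzyloxy)-2-methoxy-6-methylbenzoate
Product: 9 [5-(benzyloxy)-3-methoxy-2-(methoxycarbonyl)phenyl]acetic acid, via benzylic lithium species 8 (not isolated)
Conditions: LiN(i-Pr)2, THF, −78 °C; then CO2; aq. HCl
Reagents that add atoms: carbon dioxide, O=C=O
Why: Lateral lithiation of an ortho-toluate followed by carboxylation; the ortho ester acidifies the methyl group far more than the benzyl ether CH2, and the hindered ester resists self-condensation at low temperature.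

Step 7
Reactants: 9 [5-(benzyloxy)-3-methoxy-2-(methoxycarbonyl)phenyl]acetic acid; 10 (4R)-4-benzyl-1,3-oxazolidin-2-one
Product: 12 methyl 4-(benzyloxy)-2-{2-[(4R)-4-benzyl-2-oxo-1,3-oxazolidin-3-yl]-2-oxoethyl}-6-methoxybenzoate, via mixed pivalic anhydride 11 (not isolated)
Conditions: t-BuCOCl, Et3N, THF, −20 °C; then 10, LiCl, −20 °C → rt
Reagents that add atoms: none
Why: N-acylation of the oxazolidinone through a mixed anhydride; attack occurs at the unhindered arylacetyl carbonyl, not at the pivaloyl carbonyl or the di-ortho-substituted benzoate.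

Step 8
Reactants: 12 methyl 4-(benzyloxy)-2-{2-[(4R)-4-benzyl-2-oxo-1,3-oxazolidin-3-yl]-2-oxoethyl}-6-methoxybenzoate; 4 4-(benzyloxy)-2-bromo-1-(bromomethyl)benzene
Product: 14 methyl 4-(benzyloxy)-2-{(2R)-1-[(4R)-4-benzyl-2-oxo-1,3-oxazolidin-3-yl]-3-[4-(benzyloxy)-2-bromophenyl]-1-oxopropan-2-yl}-6-methoxybenzoate, via sodium enolate 13 (not isolated)
Conditions: NaN(SiMe3)2, THF, −78 °C; then 4, −78 → −40 °C
Reagents that add atoms: none
Why: Evans auxiliary alkylation; the chelated (Z)-enolate is shielded on one face by the benzyl group of the (R)-auxiliary and 4 enters from the other, which sets C3' as (R). A slight deficit of base and a cold quench keep the alpha-aryl imide from epimerising.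

Step 9
Reactants: 14 methyl 4-(benzyloxy)-2-{(2R)-1-[(4R)-4-benzyl-2-oxo-1,3-oxazolidin-3-yl]-3-[4-(benzyloxy)-2-bromophenyl]-1-oxopropan-2-yl}-6-methoxybenzoate
Product: 15 (2R)-2-[5-(benzyloxy)-2-(hydroxymethyl)-3-methoxyphenyl]-3-[4-(benzyloxy)-2-bromophenyl]propan-1-ol
Conditions: LiAlH4, THF, 0 °C
Reagents that add atoms: none
Why: Hydride reduction cleaves the imide to the primary alcohol and in the same operation reduces the benzoate to the benzylic alcohol; C3' is then no longer alpha to a carbonyl, and the aryl bromide survives at 0 °C.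

Step 10
Reactants: 15 (2R)-2-[5-(benzyloxy)-2-(hydroxymethyl)-3-methoxyphenyl]-3-[4-(benzyloxy)-2-bromophenyl]propan-1-ol
Product: 16 {4-(benzyloxy)-2-[(3R)-7-(benzyloxy)-3,4-dihydro-2H-chromen-3-yl]-6-methoxyphenyl}methanol
Conditions: Pd(OAc)2 (5 mol %), 2-(di-tert-butylphosphino)-1,1'-binaphthyl (6 mol %), Cs2CO3, toluene, 80 °C
Reagents that add atoms: none
Why: Palladium-catalysed intramolecular C–O coupling (Buchwald–Hartwig etherification) closes ring E by attack of the aliphatic alkoxide on the arylpalladium bromide; the bulky phosphine favours C–O reductive elimination over beta-hydride elimination. The benzylic hydroxyl would have to close an eight-membered ring and should stay free.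

Step 11
Reactants: 16 {4-(benzyloxy)-2-[(3R)-7-(benzyloxy)-3,4-dihydro-2H-chromen-3-yl]-6-methoxyphenyl}methanol
Product: 17 4-(benzyloxy)-2-[(3R)-7-(benzyloxy)-3,4-dihydro-2H-chromen-3-yl]-6-methoxybenzaldehyde
Conditions: MnO2, CH2Cl2, rt
Reagents that add atoms: none
Why: Oxidation of a benzylic alcohol with activated manganese dioxide; it stops at the aldehyde, and no other alcohol is present.

Step 12
Reactants: 17 4-(benzyloxy)-2-[(3R)-7-(benzyloxy)-3,4-dihydro-2H-chromen-3-yl]-6-methoxybenzaldehyde
Product: 18 2-[(E)-2-{4-(benzyloxy)-2-[(3R)-7-(benzyloxy)-3,4-dihydro-2H-chromen-3-yl]-6-methoxyphenyl}ethenyl]-4,4,5,5-tetramethyl-1,3,2-dioxaborolane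
Conditions: CH2(Bpin)2, lithium 2,2,6,6-tetramethylpiperidide, THF, 0 °C; then 17, −78 °C → rt
Reagents that add atoms: bis[(pinacolato)boryl]methane, CC1(C)OB(CB2OC(C)(C)C(C)(C)O2)OC1(C)C
Why: Boron–Wittig olefination; the lithiated geminal bis(boronate) adds to the aldehyde and syn elimination of a boron–oxygen pair gives the alkenylboronate, (E) because the aryl group and the remaining boryl group avoid each other in the four-membered transition state.

Step 13
Reactants: 19 acenaphthylene-1,2-dione
Product: 20 cis-1,2-dimethyl-1,2-dihydroacenaphthylene-1,2-diol (meso)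
Conditions: AlMe3 (excess), toluene, 0 °C → rt; then 1 M HCl
Reagents that add atoms: trimethylaluminium, C[Al](C)C
Why: Double 1,2-addition of a methylaluminium reagent to a 1,2-diketone; the second methyl group should add anti to the bulky aluminium alkoxide, which gives the cis diol needed for a cyclic boronic ester.

Step 14
Reactants: 18 2-[(E)-2-{4-(benzyloxy)-2-[(3R)-7-(benzyloxy)-3,4-dihydro-2H-chromen-3-yl]-6-methoxyphenyl}ethenyl]-4,4,5,5-tetramethyl-1,3,2-dioxaborolane; 20 cis-1,2-dimethyl-1,2-dihydroacenaphthylene-1,2-diol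
Product: 22 cyclic boronic ester of diol 20 and [(E)-2-{4-(benzyloxy)-2-[(3R)-7-(benzyloxy)-3,4-dihydro-2H-chromen-3-yl]-6-methoxyphenyl}ethenyl]boronic acid, via alkenylboronic acid 21 (not isolated)
Conditions: NaIO4, NH4OAc, acetone/H2O, rt; then 20, MgSO4, CH2Cl2, rt
Reagents that add atoms: none
Why: Periodate cleaves the pinacol unit oxidatively to free the boronic acid, which condenses with the cis diol under dehydrating conditions; alkene geometry and C3' are untouched. The exchange is made because only the hindered diol ester is expected to resist direct transmetallation in step 20.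

Step 15
Reactants: 23 3,4-dimethoxyphenol
Product: 24 2-bromo-4,5-dimethoxyphenol
Conditions: NBS, CH2Cl2, −20 → 0 °C
Reagents that add atoms: N-bromosuccinimide, O=C1CCC(=O)N1Br
Why: Electrophilic aromatic bromination at the position ortho to the hydroxyl and para to the 3-methoxy group, the most activated and least hindered site.

Step 16
Reactants: 24 2-bromo-4,5-dimethoxyphenol
Product: 25 1-(benzyloxy)-2-bromo-4,5-dimethoxybenzene
Conditions: BnBr, K2CO3, DMF, rt
Reagents that add atoms: benzyl bromide, BrCc1ccccc1
Why: Williamson ether synthesis on the only hydroxyl.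

Step 17
Reactants: 26 4-(benzyloxy)-2-hydroxybenzaldehyde
Product: 27 4-(benzyloxy)-2-(methoxymethoxy)benzaldehyde
Conditions: MOMCl, i-Pr2NEt, CH2Cl2, 0 °C → rt
Reagents that add atoms: chloromethyl methyl ether, COCCl
Why: O-alkylation of the phenol to the methoxymethyl acetal; this group withstands peracid, triflation and the organometallic steps and is later removed without touching benzyl ethers.

Step 18
Reactants: 27 4-(benzyloxy)-2-(methoxymethoxy)benzaldehyde
Product: 29 4-(benzyloxy)-2-(methoxymethoxy)phenol, via aryl formate 28 (not isolated)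
Conditions: mCPBA, NaHCO3, CH2Cl2, 0 °C → rt; then K2CO3, MeOH, rt
Reagents that add atoms: 3-chloroperoxybenzoic acid, OOC(=O)c1cccc(Cl)c1
Why: Dakin-type Baeyer–Villiger oxidation; the electron-rich aryl group migrates in the Criegee intermediate to give the formate, which is methanolysed to the phenol, and the bicarbonate buffer protects the acetal.

Step 19
Reactants: 29 4-(benzyloxy)-2-(methoxymethoxy)phenol
Product: 30 4-(benzyloxy)-2-(methoxymethoxy)phenyl trifluoromethanesulfonate
Conditions: Tf2O, pyridine, CH2Cl2, 0 °C
Reagents that add atoms: trifluoromethanesulfonic anhydride, O=S(=O)(OS(=O)(=O)C(F)(F)F)C(F)(F)F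
Why: O-sulfonylation of the phenol; pyridine buffers the acid so that the acetal survives.

Step 20
Reactants: 25 1-(benzyloxy)-2-bromo-4,5-dimethoxybenzene; 22 cyclic boronic ester of diol 20 and the (E)-alkenylboronic acid; 30 4-(benzyloxy)-2-(methoxymethoxy)phenyl trifluoromethanesulfonate
Product: 33 cyclic boronic ester of diol 20 and (1R,2S)-1-[2-(benzyloxy)-4,5-dimethoxyphenyl]-2-[4-(benzyloxy)-2-(methoxymethoxy)phenyl]-2-{4-(benzyloxy)-2-[(3R)-7-(benzyloxy)-3,4-dihydro-2H-chromen-3-yl]-6-methoxyphenyl}ethylboronic acid, via aryllithium 31 (not isolated), via boron ate complex 32 (not isolated)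
Conditions: 25, t-BuLi (2 equiv), THF, −78 °C; 22, −78 °C → rt; then Pd(OAc)2 (5 mol %), (Sp,Sp)-MandyPhos Fe[C5H3(PPh2)(CH(NMe2)Ph)]2 (6 mol %), 30, KOTf, THF, 60 °C
Reagents that add atoms: none
Why: Proposed new method: aryllithium 31 adds to the boron of 22 to give ate complex 32, whose alkene is nucleophilic; oxidative addition of 30 to zerovalent palladium gives a cationic arylpalladium that binds this alkene and triggers a 1,2-metallate shift, ring B moving from boron to C3 anti to the palladium that bonds to benzylic C4, and C–C reductive elimination with retention then attaches ring A. The closest known reaction type is the palladium-catalysed enantioselective conjunctive cross-coupling of beta-alkyl alkenylboron ate complexes bearing a hindered diol with aryllithiums and aryl triflates; a beta-aryl group substituted at both ortho positions, an ortho-alkoxy migrating aryl and an ortho-substituted triflate lie outside it. No ring is closed. C3 and C4 are both new stereocentres: their relative configuration follows from the stereospecific anti addition across the (E)-alkene, and their absolute sense from the alkene face that the chiral bisphosphine lets the arylpalladium reach, with C3' on the ortho substituent of ring D as a spectator that may reinforce or oppose it. The step needs chemoselectivity for the metallate shift over direct boron-to-palladium transmetallation (Suzuki–Miyaura coupling), which the congested oxygens of diol 20 are meant to secure. It also needs migration of ring B only, which is secured because the alkenyl group is the acceptor and the diol oxygens do not migrate. KOTf is added to precipitate the bromide that would otherwise occupy the cationic palladium.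

Step 21
Reactants: 33 cyclic boronic ester of diol 20 and the (1R,2S)-1,2,2-triarylethylboronic acid
Product: 35 (2R,3S)-2-[2-(benzyloxy)-4,5-dimethoxyphenyl]-3-[4-(benzyloxy)-2-(methoxymethoxy)phenyl]-3-{4-(benzyloxy)-2-[(3R)-7-(benzyloxy)-3,4-dihydro-2H-chromen-3-yl]-6-methoxyphenyl}propan-1-ol, via homologated boronic ester 34 (not isolated)
Conditions: BrCH2Cl, n-BuLi, THF, −78 °C → rt; then NaOH, H2O2, THF/H2O, 0 °C → rt
Reagents that add atoms: bromochloromethane, ClCBr; hydrogen peroxide, OO
Why: Matteson homologation; chloromethyllithium made in the presence of 33 adds to boron and the secondary benzylic carbon migrates with retention, expelling chloride, after which oxidation of the new primary C–B bond gives the C2 alcohol. C3 keeps its configuration because the migrating carbon stays bound throughout.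

Step 22
Reactants: 35 (2R,3S)-2-[2-(benzyloxy)-4,5-dimethoxyphenyl]-3-[4-(benzyloxy)-2-(methoxymethoxy)phenyl]-3-{4-(benzyloxy)-2-[(3R)-7-(benzyloxy)-3,4-dihydro-2H-chromen-3-yl]-6-methoxyphenyl}propan-1-ol
Product: 36 (2R,3S)-2-[2-(benzyloxy)-4,5-dimethoxyphenyl]-3-[4-(benzyloxy)-2-hydroxyphenyl]-3-{4-(benzyloxy)-2-[(3R)-7-(benzyloxy)-3,4-dihydro-2H-chromen-3-yl]-6-methoxyphenyl}propan-1-ol
Conditions: 3 M HCl, MeOH/THF, 45 °C
Reagents that add atoms: none
Why: Acid-catalysed cleavage of the methoxymethyl acetal, with methanol trapping the oxocarbenium fragment; benzyl ethers, the primary alcohol and the diarylmethine are stable to dilute acid.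

Step 23
Reactants: 36 (2R,3S)-2-[2-(benzyloxy)-4,5-dimethoxyphenyl]-3-[4-(benzyloxy)-2-hydroxyphenyl]-3-{4-(benzyloxy)-2-[(3R)-7-(benzyloxy)-3,4-dihydro-2H-chromen-3-yl]-6-methoxyphenyl}propan-1-ol
Product: 37 (3R,4S)-7-(benzyloxy)-3-[2-(benzyloxy)-4,5-dimethoxyphenyl]-4-{4-(benzyloxy)-2-[(3R)-7-(benzyloxy)-3,4-dihydro-2H-chromen-3-yl]-6-methoxyphenyl}-3,4-dihydro-2H-chromene
Conditions: PPh3, DIAD, THF, 0 °C → rt
Reagents that add atoms: none
Why: Intramolecular Mitsunobu etherification; the ring A phenoxide displaces the oxyphosphonium group at primary C2 in a 6-exo-tet SN2 closure of ring C, and neither stereocentre takes part.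

Step 24
Reactants: 37 (3R,4S)-7-(benzyloxy)-3-[2-(benzyloxy)-4,5-dimethoxyphenyl]-4-{4-(benzyloxy)-2-[(3R)-7-(benzyloxy)-3,4-dihydro-2H-chromen-3-yl]-6-methoxyphenyl}-3,4-dihydro-2H-chromene
Product: 38 (3R,4S)-4-{4-hydroxy-2-[(3R)-7-hydroxy-3,4-dihydro-2H-chromen-3-yl]-6-methoxyphenyl}-3-(2-hydroxy-4,5-dimethoxyphenyl)-3,4-dihydro-2H-chromen-7-ol (target, CNP0266829.1)
Conditions: H2 (1 atm), 10% Pd/C, THF/MeOH, rt
Reagents that add atoms: none
Why: Hydrogenolysis of the four benzyl ethers; the skeleton has no benzylic C–O bond (both pyran oxygens join an arene to a non-benzylic CH2), so only the protecting groups are cleaved.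

## Compound list

1 | 2-bromo-4-hydroxybenzaldehyde | O=Cc1ccc(O)cc1Br | starting material
2 | 4-(benzyloxy)-2-bromobenzaldehyde | O=Cc1ccc(OCc2ccccc2)cc1Br | intermediate
3 | [4-(benzyloxy)-2-bromophenyl]methanol | OCc1ccc(OCc2ccccc2)cc1Br | intermediate
4 | 4-(benzyloxy)-2-bromo-1-(bromomethyl)benzene | BrCc1ccc(OCc2ccccc2)cc1Br | intermediate
5 | methyl 2,4-dihydroxy-6-methylbenzoate (methyl orsellinate) | COC(=O)c1c(C)cc(O)cc1O | starting material
6 | methyl 4-(benzyloxy)-2-hydroxy-6-methylbenzoate | COC(=O)c1c(C)cc(OCc2ccccc2)cc1O | intermediate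
7 | methyl 4-(benzyloxy)-2-methoxy-6-methylbenzoate | COC(=O)c1c(C)cc(OCc2ccccc2)cc1OC | intermediate
8 | {[5-(benzyloxy)-3-methoxy-2-(methoxycarbonyl)phenyl]methyl}lithium | COC(=O)c1c(C[Li])cc(OCc2ccccc2)cc1OC | intermediate (not isolated)
9 | [5-(benzyloxy)-3-methoxy-2-(methoxycarbonyl)phenyl]acetic acid | COC(=O)c1c(CC(=O)O)cc(OCc2ccccc2)cc1OC | intermediate
10 | (4R)-4-benzyl-1,3-oxazolidin-2-one | O=C1N[C@H](Cc2ccccc2)CO1 | starting material
11 | mixed anhydride of acid 9 and pivalic acid | COC(=O)c1c(CC(=O)OC(=O)C(C)(C)C)cc(OCc2ccccc2)cc1OC | intermediate (not isolated)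
12 | methyl 4-(benzyloxy)-2-{2-[(4R)-4-benzyl-2-oxo-1,3-oxazolidin-3-yl]-2-oxoethyl}-6-methoxybenzoate | COC(=O)c1c(CC(=O)N2[C@H](Cc3ccccc3)COC2=O)cc(OCc2ccccc2)cc1OC | intermediate
13 | sodium (Z)-enolate of imide 12 | COC(=O)c1c(/C=C(\O[Na])N2[C@H](Cc3ccccc3)COC2=O)cc(OCc2ccccc2)cc1OC | intermediate (not isolated)
14 | methyl 4-(benzyloxy)-2-{(2R)-1-[(4R)-4-benzyl-2-oxo-1,3-oxazolidin-3-yl]-3-[4-(benzyloxy)-2-bromophenyl]-1-oxopropan-2-yl}-6-methoxybenzoate | COC(=O)c1c([C@@H](Cc2ccc(OCc3ccccc3)cc2Br)C(=O)N2[C@H](Cc3ccccc3)COC2=O)cc(OCc2ccccc2)cc1OC | intermediate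
15 | (2R)-2-[5-(benzyloxy)-2-(hydroxymethyl)-3-methoxyphenyl]-3-[4-(benzyloxy)-2-bromophenyl]propan-1-ol | OCc1c([C@@H](Cc2ccc(OCc3ccccc3)cc2Br)CO)cc(OCc2ccccc2)cc1OC | intermediate
16 | {4-(benzyloxy)-2-[(3R)-7-(benzyloxy)-3,4-dihydro-2H-chromen-3-yl]-6-methoxyphenyl}methanol | OCc1c([C@@H]2COc3cc(OCc4ccccc4)ccc3C2)cc(OCc2ccccc2)cc1OC | intermediate
17 | 4-(benzyloxy)-2-[(3R)-7-(benzyloxy)-3,4-dihydro-2H-chromen-3-yl]-6-methoxybenzaldehyde | O=Cc1c([C@@H]2COc3cc(OCc4ccccc4)ccc3C2)cc(OCc2ccccc2)cc1OC | intermediate
18 | 2-[(E)-2-{4-(benzyloxy)-2-[(3R)-7-(benzyloxy)-3,4-dihydro-2H-chromen-3-yl]-6-methoxyphenyl}ethenyl]-4,4,5,5-tetramethyl-1,3,2-dioxaborolane | CC1(C)OB(/C=C/c2c(OC)cc(OCc3ccccc3)cc2[C@@H]2COc3cc(OCc4ccccc4)ccc3C2)OC1(C)C | intermediate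
19 | acenaphthylene-1,2-dione | O=C1C(=O)c2cccc3cccc1c23 | starting material
20 | cis-1,2-dimethyl-1,2-dihydroacenaphthylene-1,2-diol (meso) | C[C@@]1(O)c2cccc3cccc(c23)[C@]1(C)O | intermediate
21 | [(E)-2-{4-(benzyloxy)-2-[(3R)-7-(benzyloxy)-3,4-dihydro-2H-chromen-3-yl]-6-methoxyphenyl}ethenyl]boronic acid | OB(O)/C=C/c1c(OC)cc(OCc2ccccc2)cc1[C@@H]1COc2cc(OCc3ccccc3)ccc2C1 | intermediate (not isolated)
22 | cyclic boronic ester of diol 20 and boronic acid 21 | B1(/C=C/c2c(OC)cc(OCc3ccccc3)cc2[C@@H]2COc3cc(OCc4ccccc4)ccc3C2)O[C@]2(C)c3cccc4cccc(c34)[C@]2(C)O1 | intermediate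
23 | 3,4-dimethoxyphenol | COc1ccc(O)cc1OC | starting material
24 | 2-bromo-4,5-dimethoxyphenol | COc1cc(O)c(Br)cc1OC | intermediate
25 | 1-(benzyloxy)-2-bromo-4,5-dimethoxybenzene | COc1cc(OCc2ccccc2)c(Br)cc1OC | intermediate
26 | 4-(benzyloxy)-2-hydroxybenzaldehyde | O=Cc1ccc(OCc2ccccc2)cc1O | starting material
27 | 4-(benzyloxy)-2-(methoxymethoxy)benzaldehyde | O=Cc1ccc(OCc2ccccc2)cc1OCOC | intermediate
28 | 4-(benzyloxy)-2-(methoxymethoxy)phenyl formate | O=COc1ccc(OCc2ccccc2)cc1OCOC | intermediate (not isolated)
29 | 4-(benzyloxy)-2-(methoxymethoxy)phenol | Oc1ccc(OCc2ccccc2)cc1OCOC | intermediate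
30 | 4-(benzyloxy)-2-(methoxymethoxy)phenyl trifluoromethanesulfonate | O=S(=O)(Oc1ccc(OCc2ccccc2)cc1OCOC)C(F)(F)F | intermediate
31 | [2-(benzyloxy)-4,5-dimethoxyphenyl]lithium | [Li]c1cc(OC)c(OC)cc1OCc1ccccc1 | intermediate (not isolated)
32 | lithium borate from 31 and 22 (ate complex; configuration at boron not defined) | [Li+].COc1cc(OCc2ccccc2)c(cc1OC)[B-]1(/C=C/c2c(OC)cc(OCc3ccccc3)cc2[C@@H]2COc3cc(OCc4ccccc4)ccc3C2)O[C@]2(C)c3cccc4cccc(c34)[C@]2(C)O1 | intermediate (not isolated)
33 | cyclic boronic ester of diol 20 and (1R,2S)-1-[2-(benzyloxy)-4,5-dimethoxyphenyl]-2-[4-(benzyloxy)-2-(methoxymethoxy)phenyl]-2-{4-(benzyloxy)-2-[(3R)-7-(benzyloxy)-3,4-dihydro-2H-chromen-3-yl]-6-methoxyphenyl}ethylboronic acid | COc1cc(OCc2ccccc2)c(cc1OC)[C@H](B1O[C@]2(C)c3cccc4cccc(c34)[C@]2(C)O1)[C@@H](c1ccc(OCc2ccccc2)cc1OCOC)c1c(OC)cc(OCc2ccccc2)cc1[C@@H]1COc2cc(OCc3ccccc3)ccc2C1 | intermediate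
34 | cyclic boronic ester of diol 20 and the (2R,3S)-2,3,3-triarylpropylboronic acid (33 with CH2 inserted between C3 and boron) | COc1cc(OCc2ccccc2)c(cc1OC)[C@H](CB1O[C@]2(C)c3cccc4cccc(c34)[C@]2(C)O1)[C@@H](c1ccc(OCc2ccccc2)cc1OCOC)c1c(OC)cc(OCc2ccccc2)cc1[C@@H]1COc2cc(OCc3ccccc3)ccc2C1 | intermediate (not isolated)
35 | (2R,3S)-2-[2-(benzyloxy)-4,5-dimethoxyphenyl]-3-[4-(benzyloxy)-2-(methoxymethoxy)phenyl]-3-{4-(benzyloxy)-2-[(3R)-7-(benzyloxy)-3,4-dihydro-2H-chromen-3-yl]-6-methoxyphenyl}propan-1-ol | COc1cc(OCc2ccccc2)c(cc1OC)[C@H](CO)[C@@H](c1ccc(OCc2ccccc2)cc1OCOC)c1c(OC)cc(OCc2ccccc2)cc1[C@@H]1COc2cc(OCc3ccccc3)ccc2C1 | intermediate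
36 | (2R,3S)-2-[2-(benzyloxy)-4,5-dimethoxyphenyl]-3-[4-(benzyloxy)-2-hydroxyphenyl]-3-{4-(benzyloxy)-2-[(3R)-7-(benzyloxy)-3,4-dihydro-2H-chromen-3-yl]-6-methoxyphenyl}propan-1-ol | COc1cc(OCc2ccccc2)c(cc1OC)[C@H](CO)[C@@H](c1ccc(OCc2ccccc2)cc1O)c1c(OC)cc(OCc2ccccc2)cc1[C@@H]1COc2cc(OCc3ccccc3)ccc2C1 | intermediate
37 | (3R,4S)-7-(benzyloxy)-3-[2-(benzyloxy)-4,5-dimethoxyphenyl]-4-{4-(benzyloxy)-2-[(3R)-7-(benzyloxy)-3,4-dihydro-2H-chromen-3-yl]-6-methoxyphenyl}-3,4-dihydro-2H-chromene | COc1cc(OCc2ccccc2)c([C@@H]2COc3cc(OCc4ccccc4)ccc3[C@H]2c2c(OC)cc(OCc3ccccc3)cc2[C@@H]2COc3cc(OCc4ccccc4)ccc3C2)cc1OC | intermediate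
38 | (3R,4S)-4-{4-hydroxy-2-[(3R)-7-hydroxy-3,4-dihydro-2H-chromen-3-yl]-6-methoxyphenyl}-3-(2-hydroxy-4,5-dimethoxyphenyl)-3,4-dihydro-2H-chromen-7-ol | COc1cc(O)c([C@@H]2COc3cc(O)ccc3[C@H]2c2c(OC)cc(O)cc2[C@@H]2COc3cc(O)ccc3C2)cc1OC | target

## Step count and uncertain steps

Total step count: 24. Longest linear sequence: 15 steps from 5 (steps 4–12, 14 and 20–24). The side branches are steps 1–3 (bromide 4), step 13 (diol 20), steps 15–16 (bromide 25) and steps 17–19 (triflate 30).

**Step 20 (the proposed new method).**
- Most likely failure: ate complex 32 is diverted into direct transfer of its alkenyl or aryl group to palladium, or the arylpalladium fails to bind the alkene. The alkene is shielded by the ortho substituents of ring D and by the diol on boron, and both coupling partners carry ortho substituents.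
- Second risk: poor facial selectivity if C3' opposes the ligand.
- Fallback (known reactions; sets out from 17, 30 and 25, returns at 35):
  - Horner–Wadsworth–Emmons olefination of 17 with tert-butyl diethylphosphonoacetate (NaH, THF) gives tert-butyl (E)-3-arylacrylate F1.
  - Miyaura borylation of 30 (B2pin2, PdCl2(dppf), KOAc) gives ring A arylboronic ester F2.
  - Rhodium-catalysed asymmetric 1,4-addition of F2 to F1 (Hayashi–Miyaura reaction; Rh(acac)(C2H4)2 with the BINAP antipode that gives (S) at the future C4, aq. KOH, dioxane) gives 3,3-diarylpropanoate F3.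
  - Palladium-catalysed alpha-arylation of the lithium enolate of F3 with 25 (LiN(SiMe3)2, Pd(dba)2, P(t-Bu)3, toluene) gives 2,3,3-triarylpropanoate F4. The future C3 is epimerisable here and would be set by base equilibration and separation, with recycling of the unwanted epimer.
  - LiAlH4 reduction of F4 gives 35.

**Step 21.**
- Most likely failure: the carbenoid decomposes before it has added to the crowded boron of 33, so unchanged 33 is oxidised at C3 in the second stage.
- Fallback (sets out from 33, returns at 35):
  - Zweifel olefination (vinylmagnesium bromide, then I2 and NaOMe) replaces boron by a vinyl group with retention and gives terminal alkene F5. The vinyl nucleophile is thermally stable and can be used in excess and with warming to force ate formation.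
  - Lemieux–Johnson cleavage (OsO4 cat., NaIO4, 2,6-lutidine, dioxane/H2O), which the electron-rich arenes tolerate better than ozone, gives alpha-aryl aldehyde F6.
  - F6 is reduced at once with NaBH4 to 35, before C3 can epimerise.

**Step 14.**
- Most likely failure: protodeboronation of the free, electron-rich alkenylboronic acid 21 in the aqueous medium, or incomplete oxidative removal of the pinacol unit.
- Fallback (sets out from 18, returns at 22): aqueous KHF2 in methanol converts 18 into the isolable potassium alkenyltrifluoroborate F7 without a free boronic acid or an oxidant. Fluoride abstraction with Me3SiCl in acetonitrile in the presence of diol 20 gives 22.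

**Step 10.**
- Most likely failure: the arylpalladium intermediate is consumed by the free benzylic hydroxyl (palladium alkoxide formation and beta-hydride elimination, with loss of the bromide), or O-arylation occurs at the wrong hydroxyl.
- Fallback (sets out from 15, returns at 17):
  - Excess MnO2 oxidises the benzylic alcohol and the lactol it forms with the other hydroxyl to isochromanone F8.
  - AlMe3 and N,O-dimethylhydroxylamine hydrochloride open the lactone to hydroxy Weinreb amide F9, in which the benzylic carbon is at the carboxyl level and only the aliphatic hydroxyl is free.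
  - The same C–O coupling closes ring E to chroman Weinreb amide F10.
  - i-Bu2AlH at −78 °C reduces F10 to aldehyde 17, so step 11 is no longer needed.

## Further compounds

F1 | step 20 | tert-butyl (2E)-3-{4-(benzyloxy)-2-[(3R)-7-(benzyloxy)-3,4-dihydro-2H-chromen-3-yl]-6-methoxyphenyl}prop-2-enoate | CC(C)(C)OC(=O)/C=C/c1c(OC)cc(OCc2ccccc2)cc1[C@@H]1COc2cc(OCc3ccccc3)ccc2C1
F2 | step 20 | 2-[4-(benzyloxy)-2-(methoxymethoxy)phenyl]-4,4,5,5-tetramethyl-1,3,2-dioxaborolane | COCOc1cc(OCc2ccccc2)ccc1B1OC(C)(C)C(C)(C)O1
F3 | step 20 | tert-butyl (3S)-3-[4-(benzyloxy)-2-(methoxymethoxy)phenyl]-3-{4-(benzyloxy)-2-[(3R)-7-(benzyloxy)-3,4-dihydro-2H-chromen-3-yl]-6-methoxyphenyl}propanoate | CC(C)(C)OC(=O)C[C@@H](c1ccc(OCc2ccccc2)cc1OCOC)c1c(OC)cc(OCc2ccccc2)cc1[C@@H]1COc2cc(OCc3ccccc3)ccc2C1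
F4 | step 20 | tert-butyl (2R,3S)-2-[2-(benzyloxy)-4,5-dimethoxyphenyl]-3-[4-(benzyloxy)-2-(methoxymethoxy)phenyl]-3-{4-(benzyloxy)-2-[(3R)-7-(benzyloxy)-3,4-dihydro-2H-chromen-3-yl]-6-methoxyphenyl}propanoate | CC(C)(C)OC(=O)[C@@H](c1cc(OC)c(OC)cc1OCc1ccccc1)[C@@H](c1ccc(OCc2ccccc2)cc1OCOC)c1c(OC)cc(OCc2ccccc2)cc1[C@@H]1COc2cc(OCc3ccccc3)ccc2C1
F5 | step 21 | (3R,4S)-3-[2-(benzyloxy)-4,5-dimethoxyphenyl]-4-[4-(benzyloxy)-2-(methoxymethoxy)phenyl]-4-{4-(benzyloxy)-2-[(3R)-7-(benzyloxy)-3,4-dihydro-2H-chromen-3-yl]-6-methoxyphenyl}but-1-ene | COc1cc(OCc2ccccc2)c(cc1OC)[C@H](C=C)[C@@H](c1ccc(OCc2ccccc2)cc1OCOC)c1c(OC)cc(OCc2ccccc2)cc1[C@@H]1COc2cc(OCc3ccccc3)ccc2C1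
F6 | step 21 | (2R,3S)-2-[2-(benzyloxy)-4,5-dimethoxyphenyl]-3-[4-(benzyloxy)-2-(methoxymethoxy)phenyl]-3-{4-(benzyloxy)-2-[(3R)-7-(benzyloxy)-3,4-dihydro-2H-chromen-3-yl]-6-methoxyphenyl}propanal | COc1cc(OCc2ccccc2)c(cc1OC)[C@H](C=O)[C@@H](c1ccc(OCc2ccccc2)cc1OCOC)c1c(OC)cc(OCc2ccccc2)cc1[C@@H]1COc2cc(OCc3ccccc3)ccc2C1
F7 | step 14 | potassium trifluoro[(E)-2-{4-(benzyloxy)-2-[(3R)-7-(benzyloxy)-3,4-dihydro-2H-chromen-3-yl]-6-methoxyphenyl}ethenyl]borate | [K+].F[B-](F)(F)/C=C/c1c(OC)cc(OCc2ccccc2)cc1[C@@H]1COc2cc(OCc3ccccc3)ccc2C1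
F8 | step 10 | (4R)-6-(benzyloxy)-4-[4-(benzyloxy)-2-bromobenzyl]-8-methoxy-3,4-dihydro-1H-isochromen-1-one | O=C1OC[C@H](Cc2ccc(OCc3ccccc3)cc2Br)c2cc(OCc3ccccc3)cc(OC)c12
F9 | step 10 | 4-(benzyloxy)-2-{(2R)-1-[4-(benzyloxy)-2-bromophenyl]-3-hydroxypropan-2-yl}-N,6-dimethoxy-N-methylbenzamide | CON(C)C(=O)c1c(OC)cc(OCc2ccccc2)cc1[C@@H](Cc1ccc(OCc2ccccc2)cc1Br)CO
F10 | step 10 | 4-(benzyloxy)-2-[(3R)-7-(benzyloxy)-3,4-dihydro-2H-chromen-3-yl]-N,6-dimethoxy-N-methylbenzamide | CON(C)C(=O)c1c(OC)cc(OCc2ccccc2)cc1[C@@H]1COc2cc(OCc3ccccc3)ccc2C1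
A1 | alternative 1 | 5-(benzyloxy)-2-({4-(benzyloxy)-2-[(3R)-7-(benzyloxy)-3,4-dihydro-2H-chromen-3-yl]-6-methoxyphenyl}methyl)phenyl 2-diazo-2-[2-(tert-butyldimethylsilyloxy)-4,5-dimethoxyphenyl]acetate | COc1cc(O[Si](C)(C)C(C)(C)C)c(cc1OC)C(=[N+]=[N-])C(=O)Oc1cc(OCc2ccccc2)ccc1Cc1c(OC)cc(OCc2ccccc2)cc1[C@@H]1COc2cc(OCc3ccccc3)ccc2C1
A2 | alternative 1 | (3R,4S)-7-(benzyloxy)-3-[2-(tert-butyldimethylsilyloxy)-4,5-dimethoxyphenyl]-4-{4-(benzyloxy)-2-[(3R)-7-(benzyloxy)-3,4-dihydro-2H-chromen-3-yl]-6-methoxyphenyl}-3,4-dihydro-2H-chromen-2-one | COc1cc(O[Si](C)(C)C(C)(C)C)c(cc1OC)[C@@H]1C(=O)Oc2cc(OCc3ccccc3)ccc2[C@H]1c1c(OC)cc(OCc2ccccc2)cc1[C@@H]1COc2cc(OCc3ccccc3)ccc2C1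
A3 | alternative 2 | 1-[4-(benzyloxy)-2-(methoxymethoxy)phenyl]-3-[(3R)-7-(benzyloxy)-3,4-dihydro-2H-chromen-3-yl]prop-2-yn-1-one | O=C(C#C[C@@H]1COc2cc(OCc3ccccc3)ccc2C1)c1ccc(OCc2ccccc2)cc1OCOC
A4 | alternative 2 | 1,1-dimethoxy-3-(trimethylsilyloxy)buta-1,3-diene | C=C(O[Si](C)(C)C)C=C(OC)OC
A5 | alternative 2 | [4-(benzyloxy)-2-(methoxymethoxy)phenyl]{2-[(3R)-7-(benzyloxy)-3,4-dihydro-2H-chromen-3-yl]-4-hydroxy-6-methoxyphenyl}methanone | O=C(c1ccc(OCc2ccccc2)cc1OCOC)c1c(OC)cc(O)cc1[C@@H]1COc2cc(OCc3ccccc3)ccc2C1
A6 | alternative 3 | 5-(benzyloxy)-2-[{4-(benzyloxy)-2-[(3R)-7-(benzyloxy)-3,4-dihydro-2H-chromen-3-yl]-6-methoxyphenyl}(4-methylbenzenesulfonyl)methyl]phenol (mixture at the sulfonyl-bearing carbon) | Cc1ccc(cc1)S(=O)(=O)C(c1ccc(OCc2ccccc2)cc1O)c1c(OC)cc(OCc2ccccc2)cc1[C@@H]1COc2cc(OCc3ccccc3)ccc2C1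
A7 | alternative 3 | 3-(benzyloxy)-6-({4-(benzyloxy)-2-[(3R)-7-(benzyloxy)-3,4-dihydro-2H-chromen-3-yl]-6-methoxyphenyl}methylidene)cyclohexa-2,4-dien-1-one (alkene geometry not fixed) | O=C1C=C(OCc2ccccc2)C=CC1=Cc1c(OC)cc(OCc2ccccc2)cc1[C@@H]1COc2cc(OCc3ccccc3)ccc2C1
A8 | alternative 3 | [2-(benzyloxy)-4,5-dimethoxyphenyl]acetic acid | COc1cc(OCc2ccccc2)c(CC(=O)O)cc1OC
A9 | alternative 3 | (3R,4S)-7-(benzyloxy)-3-[2-(benzyloxy)-4,5-dimethoxyphenyl]-4-{4-(benzyloxy)-2-[(3R)-7-(benzyloxy)-3,4-dihydro-2H-chromen-3-yl]-6-methoxyphenyl}-3,4-dihydro-2H-chromen-2-one | COc1cc(OCc2ccccc2)c(cc1OC)[C@@H]1C(=O)Oc2cc(OCc3ccccc3)ccc2[C@H]1c1c(OC)cc(OCc2ccccc2)cc1[C@@H]1COc2cc(OCc3ccccc3)ccc2C1
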